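At 1.04 d the ash run, at 40 °C, stood higher than the oak run at 25 °C, with 41 % of product against 4 %. Both runs begin slowly, which suits the candidate steps: substrate and partner each become an intermediate, and the two intermediates then join to product. In theta, epsilon, zeta and beta, substrate is the limiting reagent by charge, with [substrate] charged at 31 mM below [partner] charged at 37.2 mM.

| flask | substrate | partner | temperature | remark | time |
|---|---|---|---|---|---|
| oak | 31 mM | 37.2 mM | 25 °C | run made earlier |  |
| ash | 43 mM | 37.2 mM | 40 °C | run made earlier |  |
| maple | 68 mM | 37.2 mM | 25 °C | run made earlier |  |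
| birch | 31 mM | 56 mM | 40 °C | run made earlier |  |
| theta | 31 mM (fed, over 2.5 d) | 37.2 mM |  | the addition at 10 °C, then warmed to 40 °C; the feed brings no volume worth counting | 3.0 d |
| epsilon | 31 mM | 37.2 mM | 40 °C | everything together at the start | 3.0 d |
| zeta | 31 mM (fed, over 2.5 d) | 37.2 mM | 40 °C | all else is in the flask from the start; the feed brings no volume worth counting | 3.0 d |
| beta | 31 mM | 37.2 mM (fed, over 2.5 d) | 40 °C | all else is in the flask from the start; the feed brings no volume worth counting | 3.0 d |

| run | time / d | product / % |
|---|---|---|
| oak | 0.500 | 0 |
| oak | 0.625 | 1 |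
| oak | 1.04 | 4 |
| oak | 1.67 | 4 |
| oak | 2.50 | 10 |
| oak | 4.00 | 25 |
| oak | 6.00 | 45 |
| ash | 0.333 | 6 |
| ash | 0.625 | 18 |
| ash | 1.04 | 41 |
| ash | 1.25 | 47 |
| ash | 1.67 | 60 |
| ash | 2.08 | 64 |
| ash | 2.50 | 73 |
| maple | 0.625 | 0 |
| maple | 1.25 | 1 |
| maple | 2.00 | 6 |
| maple | 2.50 | 6 |
| maple | 4.00 | 20 |
| maple | 5.00 | 27 |
| birch | 0.500 | 17 |
| birch | 1.04 | 56 |
| birch | 1.25 | 66 |
| birch | 2.08 | 92 |
| birch | 2.50 | 92 |

(each reading ± 2 percentage points)

- the numbers in the tables scatter with a standard deviation of 2 percentage points
- candidate steps: partner -> second intermediate; substrate -> open intermediate; open intermediate + second intermediate -> product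

* the flask that comes out highest in amount of product, in percent of the substrate charged, or "all alike" when all lie within 1.5 percentage points (theta / epsilon / zeta / beta / all alike)
* product at the end, in percent of the substrate charged, theta
* product at the end, in percent of the substrate charged, epsilon
* product at the end, in percent of the substrate charged, zeta
* product at the end, in percent of the substrate charged, beta

Two of us disagree about what a slow feed costs in zeta and beta, which are both held at 40 °C and read at 3.0 d. The first made the forecast, and speaks of the feed as a lag: “Feeding leaves about 1.5 d of lag, so zeta is about 52% and beta about 58%.” The forecast's figures are 14 % for theta, 81 % for epsilon, 52 % for zeta and 57 % for beta, with epsilon highest.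

The second, whose reckoning this is, follows each portion of the feed. A portion enters late by the time already gone, and averaging that lateness over a steady feed is a short integral. It gives 1.25 d, half the feed time, and this is the mean feed delay. So a fed flask at 40 °C should read roughly as the unfed flask does at 1.75 d.

The ash run read 60 % at 1.67 d and 64 % at 2.08 d, which brackets that time. Ash is a stand-in, charged with 43 mM of substrate against 31 mM in zeta, but I commit to about those figures for zeta and beta, above the forecast's.

The first keeps one region, the cold addition in theta. Oak, warmer than 10 °C, read 4 % at 1.04 d, so I expect product in theta to wait for the warming, and there I count the feed time as a block. For theta I accept the forecast's 14 %.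

Epsilon comes out highest at 85.4 %, with theta at 16.0 %, zeta at 69.4 % and beta at 66.2 %. At 2.5 d, the end of the feed, zeta held 55.9 % of product and theta 0.0201 %. The delay of 1.25 d places zeta and beta at 1.75 d on epsilon's clock, just past its 60.9 % at 1.50 d. Both came out above that, and above my ash figures too.

    partner → second intermediate (k = 0.0690 h⁻¹, Ea = 96.0 kJ mol⁻¹)
    substrate → open intermediate (k = 0.120 h⁻¹, Ea = 102 kJ mol⁻¹)
    open intermediate + second intermediate → product (k = 2.20 M⁻¹ h⁻¹, Ea = 81.0 kJ mol⁻¹)
    (constants at 40 °C)

Zeta with its feed shortened to 0.250 d carries a delay of 0.125 d, so it should read close to epsilon, as at 2.88 d. Computed, it gives 85.0 % against epsilon's 85.4 %.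

The readings are simulated with made-up constants; scatter was added.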